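All runs are calculated for an exercise; scatter was added.

**The question.** How much of what each flask has turned into product stands as target?

| setting | Friday's | Thursday's | Wednesday's | oak | elm | maple | larch |
|---|---|---|---|---|---|---|---|
| starting material | 1.4 M | 2.2 M | 1 M | 1.0 M | 1.0 M | 1.0 M | 1.0 M |
| partner | 1 M | 1 M | 2 M | 1.00 M | 1.00 M | 1.00 M | 1.00 M |
| temperature | 0 °C | 25 °C | 0 °C |  | 45 °C | 5 °C | 25 °C |
| remark | run made earlier | run made earlier | run made earlier | at 45 °C until 2.0 min, from then on at 5 °C |  |  |  |
| time |  |  |  | 2.5 min | 2.5 min | 2.5 min | 2.5 min |

| run | time / min | target / % | homo product / % |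
|---|---|---|---|
| Friday's | 3.00 | 2.3 | 2.7 |
| Friday's | 6.00 | 6.0 | 10.5 |
| Friday's | 10.0 | 11.6 | 24.4 |
| Friday's | 12.0 | 13.1 | 29.5 |
| Friday's | 20.0 | 17.6 | 44.7 |
| Friday's | 25.0 | 18.2 | 49.8 |
| Thursday's | 0.833 | 12.8 | 29.6 |
| Thursday's | 2.00 | 17.7 | 50.7 |
| Thursday's | 2.50 | 19.0 | 54.1 |
| Thursday's | 4.00 | 20.5 | 58.3 |
| Thursday's | 5.00 | 20.8 | 58.5 |
| Thursday's | 6.00 | 20.9 | 59.4 |
| Wednesday's | 2.00 | 2.2 | 0.6 |
| Wednesday's | 6.00 | 13.1 | 7.1 |
| Wednesday's | 12.0 | 25.6 | 17.8 |
| Wednesday's | 20.0 | 33.0 | 25.6 |
| Wednesday's | 25.0 | 34.8 | 27.5 |

(readings scatter by 0.3 percentage points)

- in percentages every species weighs as the starting material in it: one homo product counts as two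
- the earlier runs were read with a standard deviation of 0.3 percentage points

- the flask with the highest share of target in all that became target or homo product or isomer of the product ("all alike" if they lie within 1.5 percentage points) (oak / elm / maple / larch / all alike)
- share of target in all that became target or homo product or isomer of the product, oak
- share of target in all that became target or homo product or isomer of the product, elm
- share of target in all that became target or homo product or isomer of the product, maple
- share of target in all that became target or homo product or isomer of the product, larch

**The ledger.** Follow the starting material as fractions of its charge. Each fraction ends as target, homo product or isomer, or still waits as starting material or intermediate. The runs read target and homo product, and the rest is a gap. The asked share excludes intermediate and starting material from its denominator, so the gap cannot simply be booked as isomer.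

**Capture number.** The early lag suggests an intermediate, met either by partner or by its own kind. Partner-side product per homo product should therefore rise with partner and fall with starting material. Thursday's last reading, booking everything except homo product as partner-side, gives 1.50. This is the capture number, a selectivity factor: partner-side fraction per homo product fraction, times the charge of starting material over that of partner. At 6.00 min, with target alone as partner-side, Friday's run gives 0.800 and Wednesday's 0.923, despite very different charges. Their mean is 0.861 at 0 °C. Maple, at 5 °C, takes this cold value as it stands, and larch, at Thursday's temperature, takes 1.50. Elm, at 45 °C, takes the same rise once more, a rough 2.63.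

**Closing the books.** With equal charges, the partner-side fraction of products is the capture number over one plus itself: 46.3% for maple, 60.1% for larch and 72.4% for elm. Thursday's gap per target, 0.943, is a high estimate of isomer per target at that reading, since that gap may hold intermediate too. My reckoning therefore puts larch between 30.9% and 60.1%, and elm between 37.3% and 72.4%. Oak, hot for 2.0 min of its 2.5 min, takes elm's window. Cold maple should stay near 46.3%. The windows overlap, so I favour maple with reserve.

The forecast names maple, with maple 51%, oak 33%, elm 33% and larch 31%, reasoning “Oak equilibrated hot, and cooling freezes it”, and its elm figure stands lower than my floor.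

**The result.** Maple leads with 50.9%, then elm 46.1%, oak 44.8% and larch 35.6%.

    2 intermediate → homo product (k = 0.00699 /M/s, Ea = 44.0 kJ/mol)
    target ⇌ isomer of the product (K = 0.664, k = 0.0158 /s, Ea = 75.0 kJ/mol, ΔH = −12.0 kJ/mol)
    starting material → intermediate (k = 0.0479 /s, Ea = 82.0 kJ/mol)
    partner → decomposition product (k = 1.16 × 10⁻⁵ /s, Ea = 106 kJ/mol)
    partner + intermediate → target (k = 0.0100 /M/s, Ea = 66.0 kJ/mol)
    (constants at 25 °C)

**The neighbour.** Elm holds 68.7% of its products on the partner side, against 72.4% reckoned. The neighbour is larch with partner raised to 1.7 M. There 1.50 times the charge ratio gives 2.56, so 71.9% should be partner-side. That neighbour holds target 40.2%, isomer 23.2% and homo product 23.9%, which puts 72.6% on the partner side, and its share of target is 46.0%.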